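| setting | oak | flask |
|---|---|---|
| substrate | 34 mM | 34 mM |
| coupling partner | 85 mM | 85.0 mM |
| free catalyst | 0.34 mM | 0.34 mM |
| remark | the very flask that is asked about, followed so far |  |
| time |  | 30 h |

oak run (percent of the substrate charged)

| time / h | product / % | substrate / % |
|---|---|---|
| 0.833 | 1.5 | 98.1 |
| 2.50 | 5.4 | 95.5 |
| 4.00 | 6.8 | 92.1 |
| 6.00 | 9.5 | 88.8 |
| 10.0 | 15.8 | 82.4 |
| 12.0 | 19.7 | 80.2 |
| 15.0 | 24.1 | 74.6 |

(readings scatter by 0.5 percentage points)



- product present at 30 h, in percent of the substrate charged
- substrate present at 30 h, in percent of the substrate charged
- concentration of coupling partner at 30 h, in mM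

1. What is left of the substrate gives the rule. Oak is the flask asked about, followed so far. At 15.0 h it has 74.6% left, so I form the loss constant k = 0.0195 h⁻¹, the natural log of charge over remainder, divided by the time. The same sum on the oak readings at 6.00 h and 10.0 h gives 0.0198 h⁻¹ and 0.0194 h⁻¹. I freeze k, which treats oak as pseudo-first-order in substrate.

2. Fastest rung: using up substrate equal to c(free catalyst) takes 0.512 h, less than the first reading at 0.833 h. After that I let product trail the lost substrate by one catalyst charge, 1.00%. The gap read at 15.0 h is 1.3 percentage points.

3. Middle rung: the substrate half-life from k is 35.5 h, longer than 30 h, so I expect more substrate than product at the asked time.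

4. Slowest rung: c(coupling partner) over its starting rate of use, taking one partner per product, is 128 h. That is longer than 30 h, so I leave the partner out of k, but in the balance I take it down one for one with the substrate lost.

5. My reckoning for 30 h: substrate 55.7%, product 43.3%, partner 69.9 mM.

6. The forecast says product 45% (39% to 50%), substrate 54% (49% to 60%), partner 69.5 mM (66 mM to 72 mM). Its ground: "Any slowing from falling substrate and partner concentrations, product inhibition, or catalyst death favours the lower side". It puts substrate lower than my reckoning does.

7. The flask gives product 44.0%, substrate 55.3%, partner 69.9 mM, inside the forecast's ranges.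

    substrate + free catalyst → catalyst intermediate A (k = 3.00 M⁻¹ min⁻¹)
    2 catalyst intermediate B → spent catalyst (k = 4.20 M⁻¹ min⁻¹)
    catalyst intermediate B → released group + catalyst intermediate C (k = 0.130 min⁻¹)
    coupling partner + catalyst intermediate A → catalyst intermediate B (k = 1.80 M⁻¹ min⁻¹)
    catalyst intermediate C → free catalyst + product (k = 0.120 min⁻¹)

In this flask the step from substrate and free catalyst ran throughout, with half of its turnover done by 13.2 h, while free catalyst stood at 30.6%, 31.9% and 34.5% of its charge at 3.00 h, 15.0 h and 30.0 h, about a third. Over those hours spent catalyst, counted by the catalyst it holds, grew from 2.70% to 18.7% of the catalyst charged, and the loss constant reckoned from the 30 h substrate is 0.0197 h⁻¹, beside the frozen 0.0195 h⁻¹.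

8. The same flask read at 2.0 d: frozen k gives substrate 39.2%. The computed value is 36.9%.

The data were computed for an exercise; scatter was added.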